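**Plan**

Retrosynthesis: cut first O1–C2 of the flavanone pyranone (ring C), after placing a temporary tert-butyl ester on C3; then the C2=C3 double bond of the resulting alkylidene β-keto ester (Knoevenagel); then the biaryl bond between C5′ of ring B and C8 of the apigenin unit (Suzuki–Miyaura); last the apigenin pyranone (oxidative chalcone cyclisation).
Forward: both phloroglucinol rings come from one dibenzylated trihydroxyacetophenone; the apigenin half is built as its 8-iodide, joined to a boronated catechol aldehyde (ring B), condensed with the ring A β-keto ester, and flavanone ring C is closed last; one hydrogenolysis frees all seven phenols.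
Enabling feature: the ring A oxygen O1 sits five atoms from C2 along O1–C8a–C4a–C4–C3=C2, and C3, a plain CH2 in the target, lies alpha to the C4 carbonyl. C3 can therefore carry an ester that activates C2, gives a hydrogen-bonding catalyst a 1,3-dicarbonyl grip, and leaves afterwards as isobutene and CO2.
Stereochemistry: C2 (S), the only stereocentre, is set in the ring closure by a cinchona-derived bifunctional thiourea; afterwards the molecule meets only acid (decarboxylation) and neutral hydrogen, never base.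

Key step: step 10

Assumption on the axis: the biaryl axis between C5′ of ring B and C8 of the apigenin unit has three small ortho oxygen substituents and one hydrogen and is treated as not configurationally stable, in line with the target SMILES, which defines no axial descriptor.
Choice of the catalyst: the thiourea pseudoenantiomer that delivers the (2S) product with this alkylidene is the one used.

**Route**

Step 1
Reactants: 1 2′,4′,6′-trihydroxyacetophenone
Product: 2 1-[2,4-bis(benzyloxy)-6-hydroxyphenyl]ethan-1-one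
Conditions: BnBr (2.1 equiv), K2CO3, DMF, 60 °C
Reagents that add atoms: benzyl bromide, BrCc1ccccc1
Why: Williamson etherification with two equivalents of halide should alkylate the two non-chelated phenols, while the 2-OH, hydrogen-bonded to the acetyl carbonyl and the least nucleophilic, stays free.

Step 2
Reactants: 2 1-[2,4-bis(benzyloxy)-6-hydroxyphenyl]ethan-1-one
Product: 3 1-[4,6-bis(benzyloxy)-2-hydroxy-3-iodophenyl]ethan-1-one
Conditions: NIS (1.05 equiv), TFA (cat.), MeCN, 0 °C to rt
Reagents that add atoms: N-iodosuccinimide, O=C1CCC(=O)N1I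
Why: Electrophilic aromatic iodination should take the position flanked by the free OH and one OBn rather than the more crowded position between two OBn groups, the pattern known for 3-halogenation of 2-hydroxy-4,6-dialkoxyacetophenones; one equivalent of NIS avoids the diiodide.

Step 3
Reactants: 3 1-[4,6-bis(benzyloxy)-2-hydroxy-3-iodophenyl]ethan-1-one; 4 4-(benzyloxy)benzaldehyde
Product: 5 (E)-1-[4,6-bis(benzyloxy)-2-hydroxy-3-iodophenyl]-3-[4-(benzyloxy)phenyl]prop-2-en-1-one
Conditions: KOH (aq.), EtOH/THF, rt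
Reagents that add atoms: none
Why: Claisen–Schmidt condensation (aldol addition, then E1cB dehydration) of the methyl ketone enolate with the non-enolisable aldehyde gives the conjugated E enone; aryl iodide and benzyl ethers are inert to aqueous KOH at room temperature.

Step 4
Reactants: 5 (E)-1-[4,6-bis(benzyloxy)-2-hydroxy-3-iodophenyl]-3-[4-(benzyloxy)phenyl]prop-2-en-1-one
Product: 6 5,7-bis(benzyloxy)-2-[4-(benzyloxy)phenyl]-8-iodo-4H-chromen-4-one
Conditions: I2 (10 mol%), DMSO, 120 °C
Reagents that add atoms: none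
Why: Iodine-catalysed oxidative cyclisation of a 2′-hydroxychalcone in DMSO (oxa-Michael closure, α-iodination, loss of HI, reoxidation of HI by DMSO) closes the apigenin pyranone; the iodinated carbon next to the phenol becomes C8, where the biaryl bond is needed.

Step 5
Reactants: 7 3-bromo-4,5-dihydroxybenzaldehyde
Product: 8 3,4-bis(benzyloxy)-5-bromobenzaldehyde
Conditions: BnBr (2.3 equiv), K2CO3, DMF, 60 °C
Reagents that add atoms: benzyl bromide, BrCc1ccccc1
Why: Williamson etherification of both catechol hydroxyls; carbonate does not touch the aldehyde.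

Step 6
Reactants: 8 3,4-bis(benzyloxy)-5-bromobenzaldehyde
Product: 9 3,4-bis(benzyloxy)-5-(4,4,5,5-tetramethyl-1,3,2-dioxaborolan-2-yl)benzaldehyde
Conditions: B2pin2, Pd(dppf)Cl2 (3 mol%), KOAc, 1,4-dioxane, 90 °C
Reagents that add atoms: bis(pinacolato)diboron, CC1(C)OB(B2OC(C)(C)C(C)(C)O2)OC1(C)C
Why: Miyaura borylation (oxidative addition of zerovalent palladium into C–Br, acetate-assisted transmetalation with the diboron, reductive elimination) tolerates the aldehyde and the benzyl ethers.

Step 7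
Reactants: 6 5,7-bis(benzyloxy)-2-[4-(benzyloxy)phenyl]-8-iodo-4H-chromen-4-one; 9 3,4-bis(benzyloxy)-5-(4,4,5,5-tetramethyl-1,3,2-dioxaborolan-2-yl)benzaldehyde
Product: 10 3,4-bis(benzyloxy)-5-{5,7-bis(benzyloxy)-2-[4-(benzyloxy)phenyl]-4-oxo-4H-chromen-8-yl}benzaldehyde
Conditions: Pd(OAc)2 (5 mol%), SPhos (10 mol%), K3PO4, toluene/H2O 10:1, 90 °C
Reagents that add atoms: none
Why: Suzuki–Miyaura coupling; the bulky electron-rich biarylphosphine is chosen because the new bond is flanked by three ortho oxygen substituents (7-OBn, ring oxygen O1, 4′-OBn), and the flavone, aldehyde and benzyl ethers tolerate aqueous phosphate.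

Step 8
Reactants: 2 1-[2,4-bis(benzyloxy)-6-hydroxyphenyl]ethan-1-one
Product: 11 tert-butyl 3-[2,4-bis(benzyloxy)-6-hydroxyphenyl]-3-oxopropanoate
Conditions: LiHMDS (3.3 equiv), THF, −78 °C; Boc2O (1.05 equiv), −78 to 0 °C; then cold 1 M HCl
Reagents that add atoms: di-tert-butyl dicarbonate, CC(C)(C)OC(=O)OC(=O)OC(C)(C)C
Why: C-acylation of the lithium dianion (phenoxide plus methyl ketone enolate), as in polyanion acylations of 2′-hydroxyacetophenones, is a crossed Claisen condensation; the third equivalent of base takes up the acidic product proton, and the bulky tert-butyl ester at low temperature should disfavour lactonisation to the 4-hydroxycoumarin.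

Step 9
Reactants: 10 3,4-bis(benzyloxy)-5-{5,7-bis(benzyloxy)-2-[4-(benzyloxy)phenyl]-4-oxo-4H-chromen-8-yl}benzaldehyde; 11 tert-butyl 3-[2,4-bis(benzyloxy)-6-hydroxyphenyl]-3-oxopropanoate
Product: 12 tert-butyl 2-[2,4-bis(benzyloxy)-6-hydroxybenzoyl]-3-(3,4-bis(benzyloxy)-5-{5,7-bis(benzyloxy)-2-[4-(benzyloxy)phenyl]-4-oxo-4H-chromen-8-yl}phenyl)prop-2-enoate (E/Z mixture)
Conditions: piperidine (20 mol%), AcOH (20 mol%), toluene, 4 Å molecular sieves, rt
Reagents that add atoms: none
Why: Knoevenagel condensation through the iminium ion of the aldehyde and the enol of the β-keto ester; near-neutral piperidinium acetate at room temperature is chosen so that the hydrogen-bonded ring A phenol should not add prematurely, and the product is used as the double-bond isomer mixture.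

Step 10
Reactants: 12 tert-butyl 2-[2,4-bis(benzyloxy)-6-hydroxybenzoyl]-3-arylprop-2-enoate (aryl = the benzylated biaryl of 10; E/Z mixture)
Product: 15 (2S)-5,7-bis(benzyloxy)-2-(3,4-bis(benzyloxy)-5-{5,7-bis(benzyloxy)-2-[4-(benzyloxy)phenyl]-4-oxo-4H-chromen-8-yl}phenyl)chroman-4-one, via 3-tert-butoxycarbonyl flavanone 13 (not isolated), via 3-carboxy flavanone 14 (not isolated)
Conditions: quinidine- or quinine-derived thiourea 1-[3,5-bis(trifluoromethyl)phenyl]-3-(9-epi-6′-methoxycinchonan-9-yl)thiourea (10 mol%, the pseudoenantiomer that leads to the 2S series), toluene, −25 °C; then TsOH·H2O, 80 °C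
Reagents that add atoms: none
Why: The quinuclidine nitrogen of the bifunctional catalyst takes the proton of the ring A 2′-OH while its thiourea N–H pair binds the two carbonyl oxygens of the alkylidene β-keto ester, so the phenoxide oxygen adds to the β-carbon (the future C2) inside a hydrogen-bonded chiral ion pair and the ester enolate is protonated to 13; TsOH then silences the amine and cleaves the tert-butyl ester by loss of isobutene, and β-keto acid 14 loses CO2 through its cyclic six-membered transition state. The closest known reaction type is the cinchona-thiourea-catalysed intramolecular oxa-Michael addition of 2-hydroxyaryl alkylidene β-keto esters with one-pot acid decarboxylation to 2-arylchroman-4-ones. Ring C (O1–C2–C3–C4–C4a–C8a) is closed by O1–C2 bond formation in a 6-endo-trig mode. C2 is the only lasting new stereocentre and is set by the catalyst, which should expose one enantioface of the bound alkylidene to the tethered phenoxide; C3 of 13 is a transient, epimerisable centre (trans shown) that disappears on decarboxylation. The step needs enantioface selectivity under kinetic control and chemoselectivity for one phenol and one acceptor: the C3 ester makes C2 electrophilic enough for closure at −25 °C, where the uncatalysed and the reverse reaction should be slow, the ring A 2′-OH is the only free hydroxyl in 12, and the flavone enone of the other half is a vinylogous ester that a phenoxide does not attack. Once the acid is added no base is present, so the retro-oxa-Michael pathway that racemises 5,7-dioxygenated flavanones should stay closed during decarboxylation.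

Step 11
Reactants: 15 (2S)-5,7-bis(benzyloxy)-2-(3,4-bis(benzyloxy)-5-{5,7-bis(benzyloxy)-2-[4-(benzyloxy)phenyl]-4-oxo-4H-chromen-8-yl}phenyl)chroman-4-one
Product: 16 (2S)-2-{3,4-dihydroxy-5-[5,7-dihydroxy-2-(4-hydroxyphenyl)-4-oxo-4H-chromen-8-yl]phenyl}-5,7-dihydroxychroman-4-one (CNP0204144.1)
Conditions: H2 (1 atm), Pd/C (10 wt% palladium on carbon), THF/MeOH 1:1, rt
Reagents that add atoms: none
Why: Heterogeneous hydrogenolysis of seven primary benzyl aryl ethers under neutral conditions should leave the acid- and base-sensitive C2 centre untouched; the flavone double bond, the chelated carbonyls and the secondary cyclic C2–O1 bond react much more slowly, so the reaction is stopped as soon as the last ether has gone.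

**Compound list**

1 | 2′,4′,6′-trihydroxyacetophenone | CC(=O)c1c(O)cc(O)cc1O | starting material
2 | 1-[2,4-bis(benzyloxy)-6-hydroxyphenyl]ethan-1-one | CC(=O)c1c(O)cc(OCc2ccccc2)cc1OCc1ccccc1 | intermediate
3 | 1-[4,6-bis(benzyloxy)-2-hydroxy-3-iodophenyl]ethan-1-one | CC(=O)c1c(O)c(I)c(OCc2ccccc2)cc1OCc1ccccc1 | intermediate
4 | 4-(benzyloxy)benzaldehyde | O=Cc1ccc(OCc2ccccc2)cc1 | starting material
5 | (E)-1-[4,6-bis(benzyloxy)-2-hydroxy-3-iodophenyl]-3-[4-(benzyloxy)phenyl]prop-2-en-1-one | O=C(/C=C/c1ccc(OCc2ccccc2)cc1)c1c(O)c(I)c(OCc2ccccc2)cc1OCc1ccccc1 | intermediate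
6 | 5,7-bis(benzyloxy)-2-[4-(benzyloxy)phenyl]-8-iodo-4H-chromen-4-one | O=c1cc(-c2ccc(OCc3ccccc3)cc2)oc2c(I)c(OCc3ccccc3)cc(OCc3ccccc3)c12 | intermediate
7 | 3-bromo-4,5-dihydroxybenzaldehyde | O=Cc1cc(O)c(O)c(Br)c1 | starting material
8 | 3,4-bis(benzyloxy)-5-bromobenzaldehyde | O=Cc1cc(OCc2ccccc2)c(OCc2ccccc2)c(Br)c1 | intermediate
9 | 3,4-bis(benzyloxy)-5-(4,4,5,5-tetramethyl-1,3,2-dioxaborolan-2-yl)benzaldehyde | O=Cc1cc(OCc2ccccc2)c(OCc2ccccc2)c(B2OC(C)(C)C(C)(C)O2)c1 | intermediate
10 | 3,4-bis(benzyloxy)-5-{5,7-bis(benzyloxy)-2-[4-(benzyloxy)phenyl]-4-oxo-4H-chromen-8-yl}benzaldehyde | O=Cc1cc(OCc2ccccc2)c(OCc2ccccc2)c(-c2c(OCc3ccccc3)cc(OCc3ccccc3)c3c(=O)cc(-c4ccc(OCc5ccccc5)cc4)oc23)c1 | intermediate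
11 | tert-butyl 3-[2,4-bis(benzyloxy)-6-hydroxyphenyl]-3-oxopropanoate | CC(C)(C)OC(=O)CC(=O)c1c(O)cc(OCc2ccccc2)cc1OCc1ccccc1 | intermediate
12 | tert-butyl 2-[2,4-bis(benzyloxy)-6-hydroxybenzoyl]-3-(3,4-bis(benzyloxy)-5-{5,7-bis(benzyloxy)-2-[4-(benzyloxy)phenyl]-4-oxo-4H-chromen-8-yl}phenyl)prop-2-enoate, E/Z mixture | CC(C)(C)OC(=O)C(=Cc1cc(OCc2ccccc2)c(OCc2ccccc2)c(-c2c(OCc3ccccc3)cc(OCc3ccccc3)c3c(=O)cc(-c4ccc(OCc5ccccc5)cc4)oc23)c1)C(=O)c1c(O)cc(OCc2ccccc2)cc1OCc1ccccc1 | intermediate
13 | tert-butyl (2S,3R)-5,7-bis(benzyloxy)-2-(3,4-bis(benzyloxy)-5-{5,7-bis(benzyloxy)-2-[4-(benzyloxy)phenyl]-4-oxo-4H-chromen-8-yl}phenyl)-4-oxochromane-3-carboxylate (trans shown, C3 epimerisable) | O=C1[C@H](C(=O)OC(C)(C)C)[C@@H](c2cc(OCc3ccccc3)c(OCc3ccccc3)c(-c3c(OCc4ccccc4)cc(OCc4ccccc4)c4c(=O)cc(-c5ccc(OCc6ccccc6)cc5)oc34)c2)Oc2cc(OCc3ccccc3)cc(OCc3ccccc3)c21 | intermediate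
14 | (2S,3R)-5,7-bis(benzyloxy)-2-(3,4-bis(benzyloxy)-5-{5,7-bis(benzyloxy)-2-[4-(benzyloxy)phenyl]-4-oxo-4H-chromen-8-yl}phenyl)-4-oxochromane-3-carboxylic acid | O=C1[C@H](C(=O)O)[C@@H](c2cc(OCc3ccccc3)c(OCc3ccccc3)c(-c3c(OCc4ccccc4)cc(OCc4ccccc4)c4c(=O)cc(-c5ccc(OCc6ccccc6)cc5)oc34)c2)Oc2cc(OCc3ccccc3)cc(OCc3ccccc3)c21 | intermediate
15 | (2S)-5,7-bis(benzyloxy)-2-(3,4-bis(benzyloxy)-5-{5,7-bis(benzyloxy)-2-[4-(benzyloxy)phenyl]-4-oxo-4H-chromen-8-yl}phenyl)chroman-4-one | O=C1C[C@@H](c2cc(OCc3ccccc3)c(OCc3ccccc3)c(-c3c(OCc4ccccc4)cc(OCc4ccccc4)c4c(=O)cc(-c5ccc(OCc6ccccc6)cc5)oc34)c2)Oc2cc(OCc3ccccc3)cc(OCc3ccccc3)c21 | intermediate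
16 | (2S)-2-{3,4-dihydroxy-5-[5,7-dihydroxy-2-(4-hydroxyphenyl)-4-oxo-4H-chromen-8-yl]phenyl}-5,7-dihydroxychroman-4-one (CNP0204144.1) | O=C1C[C@@H](c2cc(O)c(O)c(-c3c(O)cc(O)c4c(=O)cc(-c5ccc(O)cc5)oc34)c2)Oc2cc(O)cc(O)c21 | target

**Step count and risks**

Total step count: 11. Longest linear sequence: 8 steps (steps 1, 2, 3, 4, 7, 9, 10, 11, from 1 to 16).

Steps most likely to fail:

Step 10. The 6′-benzyloxy group twists the aroyl carbonyl and may weaken the two-point binding to the thiourea, giving poor enantioface discrimination; optical purity may also erode by reversible ring opening during the hot acid treatment. The fallback sets out from 12 and comes back at 15. Ring closure of 12 with an achiral amine (DABCO, toluene, rt) should give the racemic trans tert-butyl 4-oxochromane-3-carboxylate F1. TsOH at 80 °C should convert it through the racemic 3-carboxylic acid F2 into the racemic benzyl-protected flavanone F3. Kinetic resolution by asymmetric transfer hydrogenation (RhCl(Cp*)[(R,R)-TsDPEN], HCO2H/Et3N, EtOAc, rt, stopped near half conversion) should reduce the (2R) ketone to the cis (2R,4R)-flavan-4-ol F4, which is separated. This follows from the rule that the (R,R) catalyst gives (R) carbinols from aryl ketones, with hydride arriving anti to the 2-aryl group. The unreacted (2S) ketone is 15 and goes on to step 11.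

Step 7. Transmetalation at the tri-ortho-substituted axis may be slow, so that protodeboronation of the ortho-alkoxy boronate and reductive deiodination of the flavone win. The fallback sets out from 8 (with 6) and comes back at 10. The aldehyde of 8 is masked with ethylene glycol (TsOH cat., toluene, azeotropic removal of water) as 2-[3,4-bis(benzyloxy)-5-bromophenyl]-1,3-dioxolane F5. Bromine–lithium exchange (n-BuLi, THF, −78 °C) gives the aryllithium F6, and ZnCl2 converts it at once into the arylzinc chloride F7. Negishi coupling of F7 with 6 (Pd(OAc)2, SPhos, THF, 60 °C) should give the biaryl dioxolane F8, since organozinc transmetalation is faster and needs no base. Aqueous HCl in THF at rt then releases 10.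

Step 8. The enolate or the phenoxide may be acylated on oxygen instead of carbon, or the product may lactonise to the 4-hydroxycoumarin. The fallback sets out from 2 and comes back at 11. The phenol is deliberately acylated (Boc2O, DMAP cat., Et3N, CH2Cl2, rt) to 2-acetyl-3,5-bis(benzyloxy)phenyl tert-butyl carbonate F9. LiHMDS (2.2 equiv, THF, −78 to 0 °C) should then move the alkoxycarbonyl group from oxygen to the enolate carbon through a six-membered tetrahedral intermediate (Baker–Venkataraman-type rearrangement with phenoxide as leaving group), giving 11 after cold acid work-up.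

Further compounds

F1 | step 10 | racemic trans tert-butyl 5,7-bis(benzyloxy)-2-aryl-4-oxochromane-3-carboxylate (aryl as in 13) | O=C1C(C(=O)OC(C)(C)C)C(c2cc(OCc3ccccc3)c(OCc3ccccc3)c(-c3c(OCc4ccccc4)cc(OCc4ccccc4)c4c(=O)cc(-c5ccc(OCc6ccccc6)cc5)oc34)c2)Oc2cc(OCc3ccccc3)cc(OCc3ccccc3)c21
F2 | step 10 | racemic trans 5,7-bis(benzyloxy)-2-aryl-4-oxochromane-3-carboxylic acid (aryl as in 14) | O=C1C(C(=O)O)C(c2cc(OCc3ccccc3)c(OCc3ccccc3)c(-c3c(OCc4ccccc4)cc(OCc4ccccc4)c4c(=O)cc(-c5ccc(OCc6ccccc6)cc5)oc34)c2)Oc2cc(OCc3ccccc3)cc(OCc3ccccc3)c21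
F3 | step 10 | racemic 5,7-bis(benzyloxy)-2-(3,4-bis(benzyloxy)-5-{5,7-bis(benzyloxy)-2-[4-(benzyloxy)phenyl]-4-oxo-4H-chromen-8-yl}phenyl)chroman-4-one | O=C1CC(c2cc(OCc3ccccc3)c(OCc3ccccc3)c(-c3c(OCc4ccccc4)cc(OCc4ccccc4)c4c(=O)cc(-c5ccc(OCc6ccccc6)cc5)oc34)c2)Oc2cc(OCc3ccccc3)cc(OCc3ccccc3)c21
F4 | step 10 | (2R,4R)-5,7-bis(benzyloxy)-2-(3,4-bis(benzyloxy)-5-{5,7-bis(benzyloxy)-2-[4-(benzyloxy)phenyl]-4-oxo-4H-chromen-8-yl}phenyl)chroman-4-ol | O[C@@H]1C[C@H](c2cc(OCc3ccccc3)c(OCc3ccccc3)c(-c3c(OCc4ccccc4)cc(OCc4ccccc4)c4c(=O)cc(-c5ccc(OCc6ccccc6)cc5)oc34)c2)Oc2cc(OCc3ccccc3)cc(OCc3ccccc3)c21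
F5 | step 7 | 2-[3,4-bis(benzyloxy)-5-bromophenyl]-1,3-dioxolane | Brc1cc(C2OCCO2)cc(OCc2ccccc2)c1OCc1ccccc1
F6 | step 7 | [2,3-bis(benzyloxy)-5-(1,3-dioxolan-2-yl)phenyl]lithium | [Li]c1cc(C2OCCO2)cc(OCc2ccccc2)c1OCc1ccccc1
F7 | step 7 | [2,3-bis(benzyloxy)-5-(1,3-dioxolan-2-yl)phenyl]zinc chloride | Cl[Zn]c1cc(C2OCCO2)cc(OCc2ccccc2)c1OCc1ccccc1
F8 | step 7 | 5,7-bis(benzyloxy)-2-[4-(benzyloxy)phenyl]-8-[2,3-bis(benzyloxy)-5-(1,3-dioxolan-2-yl)phenyl]-4H-chromen-4-one | C1COC(O1)c1cc(OCc2ccccc2)c(OCc2ccccc2)c(-c2c(OCc3ccccc3)cc(OCc3ccccc3)c3c(=O)cc(-c4ccc(OCc5ccccc5)cc4)oc23)c1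
F9 | step 8 | 2-acetyl-3,5-bis(benzyloxy)phenyl tert-butyl carbonate | CC(=O)c1c(OC(=O)OC(C)(C)C)cc(OCc2ccccc2)cc1OCc1ccccc1
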